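- The protic impurity cannot quench more starting complex than its own charge, since each turn takes one of each: 19.4 % of the starting complex charged in cedar and 40.3 % in ash.

all flasks: starting complex 0.62 M; incoming ligand 0.600 equiv; time 12 s

| run | protic impurity |
|---|---|
| cedar | 0.120 M |
| ash | 0.250 M |

    starting complex + incoming ligand → leaving ligand + complex with one exchanged (k1 = 0.10 M⁻¹ s⁻¹)
    complex with one exchanged + incoming ligand → leaving ligand + complex with two exchanged (k2 = 0.28 M⁻¹ s⁻¹)
    protic impurity + starting complex → quenched substrate (k3 = 0.35 M⁻¹ s⁻¹)
    2 starting complex → self-condensation product (k4 = 0.091 M⁻¹ s⁻¹)
    complex with two exchanged + incoming ligand → over-reaction product (k5 = 0.12 M⁻¹ s⁻¹)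

- which of these there is most of at the end, counted by the starting complex in it, cedar (starting complex / complex with two exchanged / complex with one exchanged / over-reaction product)
- which of these there is most of at the end, counted by the starting complex in it, ash (starting complex / complex with two exchanged / complex with one exchanged / over-reaction product)
- amount of the one of these that there is most of at the end, in percent of the starting complex charged, cedar
- amount of the one of these that there is most of at the end, in percent of the starting complex charged, ash

- percent here means starting complex units held: one self-condensation product counts as two
- two of one species on the left: rate k times its square, two consumed each time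
- run time (cedar): 12 s

- I start with the balance of the protic impurity. Its left-over fraction is exp(−k·E), with k = 0.35 M⁻¹ s⁻¹ and E, the exposure, the time integral of c(starting complex).
- Self-condensation by itself gives an exposure of 4.70 M·s by 12 s. The other steps take starting complex away, so this is a ceiling on E in both flasks.
- The quench ceiling is the impurity charge times the fraction lost at that ceiling exposure, as a share of the starting complex charged: 32.6 % in ash and 15.6 % in cedar.
- My first number holds the impurity and the incoming ligand at their charges, as pseudo-first-order drains beside self-condensation. With 0.0792 s⁻¹ in cedar and 0.125 s⁻¹ in ash, the closed form leaves 20.6 % in cedar and 13.2 % in ash.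
- The weak link is the impurity held at its charge, since its half-life at the charged concentrations, 3.2 s, is a quarter of the run. So I reforge it: I take the quench ceiling off the charge at the start and keep the ligand drain 0.0372 s⁻¹. That leaves 28.1 % in cedar and 24.9 % in ash.
- The same exposure ceiling lets the incoming ligand, at 0.10 M⁻¹ s⁻¹, pull at most 22.5 % of the starting complex into all exchanged forms together. That ceiling is less than my figure for starting complex in either flask, so I commit to starting complex in both.
- The forecast says starting complex at 28.2 % in cedar and starting complex at 22.4 % in ash, which is lower than my ash figure. Its conclusion: “Starting complex therefore remains the largest in both runs.”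
- The flasks give starting complex at 28.3 % in cedar and starting complex at 22.6 % in ash, so my ash figure runs 2.3 percentage points high.
- In ash, self-condensation had 82 % of its turnover to the end behind it at 6.00 s, by when the protic impurity stood at 45.2 % of its charge. Exchange went on after that, with 59.4 % of the incoming ligand still free at 12.0 s and complex with two exchanged rising from 2.83 % to 5.93 %. Quenched substrate ends at 14.2 % in cedar and 27.9 % in ash, under the ceilings.
- The answer for ash turns with the time of reading: starting complex and complex with two exchanged hold the same at 27.5 s.
- Ash read at 50 s has an exposure ceiling of 10.4 M·s, so its quench ceiling is 39.3 %. That flask holds 34.9 % of quenched substrate, and its starting complex, at 4.70 %, now stands below complex with two exchanged at 10.7 %.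

(The numbers of this flask are made up; the flask was simulated.)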